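## Retrosynthetic overview

1. The target is read as methyl 15-acetoxy-5β-labd-8(17)-en-19-oate (labdane numbering used throughout): rings A/B are cis-fused, with H-5, CH3-20, CO2Me-19 and the C9 side chain all on the β face, and C13 is S.
2. C8=C17 goes back to a C8 ketone (methylenation). C9–C11 goes back to a convex-face alkylation of the C8/C9 enolate with a C5 iodide cut from (S)-citronellol, which supplies C13.
3. Ring B (C5–C6–C7–C8–C9–C10) is not closed at six atoms: C6, C7, C8 and C9 come in as a four-membered ring, 3-(benzyloxy)cyclobutanone, and the C5=C10 double bond of a ring A cyclohexene is inserted into its C6–C9 bond (two-atom ring expansion, formal [4+2]).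
4. Enabling feature: in ring B the C8 carbonyl carbon (later C8=C17) stands 1,3 to C6, so C6–C7–C8–C9 is a latent 3-alkoxycyclobutanone; C10 is a tertiary, cation-stabilising olefin carbon of the cis C5–C10 fusion, and the C4 quaternary ester next to C5 controls the face.
5. Order of ring formation: ring A first (C4 set by a chiral lithio-enamine methylation), then ring B by ring expansion across ring A, then the side chain at C9 and the exocyclic methylene.

Key step: step 6

Remark on the chemistry (assumption): the chelated lithio-enamine 4 from the D-valine ester is taken to be methylated in toluene/HMPA on the face that leads to (S)-6; if the opposite sense were found, the L-valine ester would be used and nothing else would change. Compounds 1, 2, 12 and 15 are taken as commercial.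

## Route

Step 1
Reactants: 1 methyl 2-oxocyclohexane-1-carboxylate; 2 D-valine tert-butyl ester
Product: 3 methyl 2-{[(2R)-1-tert-butoxy-3-methyl-1-oxobutan-2-yl]amino}cyclohex-1-ene-1-carboxylate
Conditions: BF3·OEt2 (cat.), benzene, reflux, Dean–Stark
Reagents that add atoms: none
Why: Condensation of the ketone of the β-keto ester with the primary amine (enamine formation) should give the hydrogen-bonded vinylogous carbamate that carries the chiral auxiliary, with no new stereocentre.

Step 2
Reactants: 3 methyl 2-{[(2R)-1-tert-butoxy-3-methyl-1-oxobutan-2-yl]amino}cyclohex-1-ene-1-carboxylate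
Product: 6 methyl (1S)-1-methyl-2-oxocyclohexane-1-carboxylate, via lithio-enamine 4 (not isolated), via methylated imine 5 (not isolated)
Conditions: LiN(i-Pr)2 (LDA), toluene, −78 °C; HMPA (1 equiv), MeI, −78 °C; then aq. citric acid, rt
Reagents that add atoms: iodomethane, CI; water, O
Why: Auxiliary-controlled alkylation of a chelated lithio-enamine (chiral aza-enolate alkylation): MeI should enter on the Re face of the future C4 in the chelate, and mild acid hydrolysis of imine 5 should release the quaternary (S)-keto ester and the auxiliary.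

Step 3
Reactants: 6 methyl (1S)-1-methyl-2-oxocyclohexane-1-carboxylate
Product: 8 methyl (1S)-1,3-dimethyl-2-oxocyclohexane-1-carboxylate, via lithium enolate 7 (not isolated)
Conditions: LiN(i-Pr)2 (LDA), THF, −78 °C; MeI, −78 → −40 °C
Reagents that add atoms: iodomethane, CI
Why: Kinetic enolate alkylation: C3 (labdane C10) is the only enolisable position of 6, so the future CH3-20 should be installed regiospecifically, and the new C3 stereocentre (both epimers accepted) is erased in step 4.

Step 4
Reactants: 8 methyl (1S)-1,3-dimethyl-2-oxocyclohexane-1-carboxylate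
Product: 10 methyl (1S)-1,3-dimethyl-2-{[(trifluoromethyl)sulfonyl]oxy}cyclohex-2-ene-1-carboxylate, via potassium enolate 9 (not isolated)
Conditions: KN(SiMe3)2, THF, −78 → 0 °C; PhNTf2, −78 °C → rt
Reagents that add atoms: N-phenylbis(trifluoromethanesulfonimide), O=S(=O)(N(c1ccccc1)S(=O)(=O)C(F)(F)F)C(F)(F)F
Why: Enol triflate formation: 8 can enolise only toward C3, and O-sulfonylation of the tetrasubstituted potassium enolate should fix the C2=C3 (labdane C5=C10) double bond without touching the quaternary centre.

Step 5
Reactants: 10 methyl (1S)-1,3-dimethyl-2-{[(trifluoromethyl)sulfonyl]oxy}cyclohex-2-ene-1-carboxylate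
Product: 11 methyl (1S)-1,3-dimethylcyclohex-2-ene-1-carboxylate
Conditions: Pd(OAc)2 (5 mol %), PPh3, HCO2H, Bu3N, DMF, 60 °C
Reagents that add atoms: none
Why: Palladium-catalysed formate reduction of an enol triflate (oxidative addition, decarboxylative hydride transfer, reductive elimination) should replace OTf by H and deliver the ring A olefin with the C4 stereocentre intact.

Step 6
Reactants: 11 methyl (1S)-1,3-dimethylcyclohex-2-ene-1-carboxylate; 12 3-(benzyloxy)cyclobutan-1-one
Product: 14 methyl (1S,4aR,8aS)-1,4a-dimethyl-6-oxo-1,2,3,4,4a,5,6,8a-octahydronaphthalene-1-carboxylate, via benzyloxy ketone 13 (not isolated)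
Conditions: SnCl4 (1.2 equiv), CH2Cl2, −78 → −30 °C (11 in excess); then DBU, −30 → 0 °C
Reagents that add atoms: none
Why: Proposed new method: SnCl4 should open the donor–acceptor cyclobutanone 12 at its C6–C9 bond to a 1,4-zwitterion (benzyloxycarbenium ion at C6, tin enolate C8=C9), the carbenium carbon should add to C5 of the trisubstituted olefin of 11 (Prins-type, Markovnikov, tertiary cation at C10) and the enolate carbon C9 should then collapse onto C10, so that C5 and C10 are inserted into the four-membered ring and this ring becomes ring B, after which DBU removes benzyl alcohol from 13 (E1cB) to give the enone. The closest known reaction type is the Lewis acid-promoted formal [4+2] cycloaddition of 3-alkoxycyclobutanones with allylsilanes, silyl enol ethers, carbonyl compounds and tethered simple alkenes; new here is an untethered, unactivated trisubstituted cycloalkene as the two-atom partner. Ring B is closed by an intermolecular C5–C6 bond formation followed by a six-membered cation–enolate ring closure (C9–C10) through a chair-like arrangement. C5 should be set by axial attack anti to the pseudoaxial CO2Me on C4 (the CH3 on C4 sits pseudoequatorially), and C10 by closure on the same face, because the new C5 side chain stays axial to avoid A(1,2) strain with CH3-20 on the cationic C10 and so holds the enolate under the α face, which gives the cis fusion with H-5 and CH3-20 both β. The step needs regioselectivity (secured by the tertiary cation at C10), face selectivity and cis closure (both secured by the C4 quaternary centre), and the two C6 epimers of 13 converge in the elimination.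

Step 7
Reactants: 15 (S)-citronellol
Product: 16 (S)-citronellyl acetate
Conditions: Ac2O, pyridine, DMAP (cat.), CH2Cl2, 0 °C → rt
Reagents that add atoms: acetic anhydride, CC(=O)OC(C)=O
Why: DMAP-catalysed O-acylation of the primary alcohol should install the acetate of the target at the start, so that C15 needs no protecting group.

Step 8
Reactants: 16 (S)-citronellyl acetate
Product: 17 (4S)-6-acetoxy-4-methylhexanoic acid
Conditions: RuCl3·xH2O (2 mol %), NaIO4, CCl4/MeCN/H2O, rt
Reagents that add atoms: sodium periodate, [Na+].[O-]I(=O)(=O)=O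
Why: RuO4-catalysed oxidative cleavage of the trisubstituted olefin should give the carboxylic acid and acetone directly, the acetate and the remote stereocentre being inert.

Step 9
Reactants: 17 (4S)-6-acetoxy-4-methylhexanoic acid
Product: 18 (3R)-5-iodo-3-methylpentyl acetate
Conditions: PhI(OAc)2, I2, cyclohexane, hν (tungsten lamp), reflux
Reagents that add atoms: iodine, II
Why: Hunsdiecker-type iododecarboxylation through an acyl hypoiodite (radical chain) should remove one carbon and give the primary iodide that carries C11–C16, the descriptor changing from S to R only through the priority of iodine.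

Step 10
Reactants: 14 methyl (1S,4aR,8aS)-1,4a-dimethyl-6-oxo-1,2,3,4,4a,5,6,8a-octahydronaphthalene-1-carboxylate; 18 (3R)-5-iodo-3-methylpentyl acetate
Product: 20 methyl (1S,4aS,5R,8aS)-5-[(3S)-5-acetoxy-3-methylpentyl]-1,4a-dimethyl-6-oxo-1,2,3,4,4a,5,6,8a-octahydronaphthalene-1-carboxylate, via lithium dienolate 19 (not isolated)
Conditions: LiN(i-Pr)2 (LDA), THF, −78 °C; 18, HMPA, −78 → −20 °C
Reagents that add atoms: none
Why: Kinetic α′-deprotonation of the enone at C9 followed by SN2 alkylation of the cross-conjugated dienolate: the iodide should approach C9 on the convex β face, anti to the pseudoaxial C1 of ring A that covers the α face, so that the side chain ends cis to CH3-20 (the descriptors of C9 and C10 change only through priorities).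

Step 11
Reactants: 20 methyl (1S,4aS,5R,8aS)-5-[(3S)-5-acetoxy-3-methylpentyl]-1,4a-dimethyl-6-oxo-1,2,3,4,4a,5,6,8a-octahydronaphthalene-1-carboxylate
Product: 21 methyl (1S,4aS,5R,8aS)-5-[(3S)-5-acetoxy-3-methylpentyl]-1,4a-dimethyl-6-oxodecahydronaphthalene-1-carboxylate
Conditions: H2 (1 atm), 10% Pd/C, EtOAc, rt
Reagents that add atoms: none
Why: Heterogeneous catalytic hydrogenation should saturate only the conjugated C6=C7 bond under neutral conditions, so that the epimerisable C9 centre next to the ketone is not disturbed and no new stereocentre arises.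

Step 12
Reactants: 21 methyl (1S,4aS,5R,8aS)-5-[(3S)-5-acetoxy-3-methylpentyl]-1,4a-dimethyl-6-oxodecahydronaphthalene-1-carboxylate
Product: 22 methyl (1S,4aR,5S,8aS)-5-[(3S)-5-acetoxy-3-methylpentyl]-1,4a-dimethyl-6-methylidenedecahydronaphthalene-1-carboxylate
Conditions: Zn, CH2Br2, TiCl4, THF/CH2Cl2, 0 °C → rt
Reagents that add atoms: dibromomethane, BrCBr
Why: Lombardo methylenation (a non-basic gem-dizinc/TiCl4 methylene transfer) should convert the hindered, enolisable C8 ketone into the exocyclic C8=C17 methylene without epimerising C9 and without attacking the methyl ester or the acetate.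

## Compound list

1 | methyl 2-oxocyclohexane-1-carboxylate | COC(=O)C1CCCCC1=O | starting material
2 | D-valine tert-butyl ester | CC(C)[C@@H](N)C(=O)OC(C)(C)C | starting material
3 | methyl 2-{[(2R)-1-tert-butoxy-3-methyl-1-oxobutan-2-yl]amino}cyclohex-1-ene-1-carboxylate | COC(=O)C1=C(N[C@H](C(C)C)C(=O)OC(C)(C)C)CCCC1 | intermediate
4 | N-lithio derivative of 3 (chelated lithio-enamine) | [Li+].COC(=O)C1=C([N-][C@H](C(C)C)C(=O)OC(C)(C)C)CCCC1 | intermediate
5 | methyl (1S)-2-{[(2R)-1-tert-butoxy-3-methyl-1-oxobutan-2-yl]imino}-1-methylcyclohexane-1-carboxylate | COC(=O)[C@@]1(C)CCCCC1=N[C@H](C(C)C)C(=O)OC(C)(C)C | intermediate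
6 | methyl (1S)-1-methyl-2-oxocyclohexane-1-carboxylate | COC(=O)[C@@]1(C)CCCCC1=O | intermediate
7 | lithium enolate of 6 (C2=C3) | [Li+].COC(=O)[C@@]1(C)CCCC=C1[O-] | intermediate
8 | methyl (1S)-1,3-dimethyl-2-oxocyclohexane-1-carboxylate (both C3 epimers) | COC(=O)[C@@]1(C)CCCC(C)C1=O | intermediate
9 | potassium enolate of 8 | [K+].COC(=O)[C@@]1(C)CCCC(C)=C1[O-] | intermediate
10 | methyl (1S)-1,3-dimethyl-2-{[(trifluoromethyl)sulfonyl]oxy}cyclohex-2-ene-1-carboxylate | COC(=O)[C@@]1(C)CCCC(C)=C1OS(=O)(=O)C(F)(F)F | intermediate
11 | methyl (1S)-1,3-dimethylcyclohex-2-ene-1-carboxylate (ring A; labdane C4 and C5=C10) | COC(=O)[C@@]1(C)CCCC(C)=C1 | intermediate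
12 | 3-(benzyloxy)cyclobutan-1-one | O=C1CC(OCc2ccccc2)C1 | starting material
13 | methyl 8-(benzyloxy)-1,4a-dimethyl-6-oxodecahydronaphthalene-1-carboxylate, cis-fused, ring stereocentres as in 14, both C8 epimers (labdane: 6-benzyloxy-8-ketone) | O=C1CC(OCc3ccccc3)[C@H]2[C@](C)(CCC[C@]2(C)C(=O)OC)C1 | intermediate
14 | methyl (1S,4aR,8aS)-1,4a-dimethyl-6-oxo-1,2,3,4,4a,5,6,8a-octahydronaphthalene-1-carboxylate (cis-fused enone; labdane: 8-oxo-6-ene, 5β-H) | O=C1C=C[C@H]2[C@](C)(CCC[C@]2(C)C(=O)OC)C1 | intermediate
15 | (S)-citronellol, (3S)-3,7-dimethyloct-6-en-1-ol | CC(C)=CCC[C@H](C)CCO | starting material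
16 | (S)-citronellyl acetate | CC(C)=CCC[C@H](C)CCOC(C)=O | intermediate
17 | (4S)-6-acetoxy-4-methylhexanoic acid | OC(=O)CC[C@H](C)CCOC(C)=O | intermediate
18 | (3R)-5-iodo-3-methylpentyl acetate | ICC[C@H](C)CCOC(C)=O | intermediate
19 | lithium cross-conjugated dienolate of 14 (O–C8=C9, C6=C7) | [Li+].[O-]C1=C[C@@]2(C)CCC[C@](C)(C(=O)OC)[C@H]2C=C1 | intermediate
20 | methyl (1S,4aS,5R,8aS)-5-[(3S)-5-acetoxy-3-methylpentyl]-1,4a-dimethyl-6-oxo-1,2,3,4,4a,5,6,8a-octahydronaphthalene-1-carboxylate | O=C1C=C[C@H]2[C@](C)(CCC[C@]2(C)C(=O)OC)[C@H]1CC[C@H](C)CCOC(C)=O | intermediate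
21 | methyl (1S,4aS,5R,8aS)-5-[(3S)-5-acetoxy-3-methylpentyl]-1,4a-dimethyl-6-oxodecahydronaphthalene-1-carboxylate | O=C1CC[C@H]2[C@](C)(CCC[C@]2(C)C(=O)OC)[C@H]1CC[C@H](C)CCOC(C)=O | intermediate
22 | methyl (1S,4aR,5S,8aS)-5-[(3S)-5-acetoxy-3-methylpentyl]-1,4a-dimethyl-6-methylidenedecahydronaphthalene-1-carboxylate (methyl 15-acetoxy-5β-labd-8(17)-en-19-oate) | C=C1CC[C@H]2[C@](C)(CCC[C@]2(C)C(=O)OC)[C@H]1CC[C@H](C)CCOC(C)=O | target

## Step count and risks

Total step count: 12. Longest linear sequence: 9 steps (steps 1–6 and 10–12).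

Steps most likely to fail:

1. Step 6 (Proposed new method). The ring-opened zwitterion may not be captured by the hindered olefin and may instead eliminate or oligomerise. The C10 cation may lose a proton or be trapped by the neighbouring ester instead of the enolate. The addition may also occur on the other face of ring A, or the ring may close trans. The fallback uses known chemistry, sets out from 11 and comes back at 14. Dichloroketene (Cl3CCOCl, Zn–Cu, Et2O) should add suprafacially across C5=C10, with C=O going to C5 and CCl2 to C10 and the four-membered ring enforcing the cis fusion, to give the dichlorocyclobutanone F1. CH2N2 should insert a CH2 on the unchlorinated side to give the dichlorocyclopentanone F2. Et3N/Me3SiOTf should give the silyl enol ether F3, since only C6 can enolise. Et2Zn/CH2I2 should give the siloxycyclopropane F4. FeCl3 in DMF should open the inner cyclopropane bond (Saegusa–Ito ring expansion, five to six) to the β-chloro ketone F5, NaOAc should eliminate HCl to the dichloro enone F6, and Zn/AcOH should remove both chlorines to give 14. Ring B would then still arise by ring expansion, in two one-carbon stages.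

2. Step 10. The SN2 reaction at the neopentyl-type enolate carbon may be slow. Proton transfer may then lead to the extended dienolate, with alkylation at C7 or epimerisation at C5, or the enolate may attack the acetate. The fallback sets out from 18 and 14 and comes back at 20. Kornblum oxidation of 18 (DMSO, NaHCO3) should give the aldehyde F7. Aldol addition of dienolate 19 to F7 at −78 °C, a fast reaction with the same convex-face approach, should give the β-hydroxy ketone F8. PhOC(S)Cl/pyridine should give the thionocarbonate F9, and Barton–McCombie deoxygenation (Bu3SnH, AIBN, toluene, 80 °C) should give 20.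

3. Step 12. Methylenation of the hindered ketone may be incomplete, or Lewis-acid enolisation may epimerise C9. The fallback sets out from 21 and comes back at 22 by a Peterson olefination. Me3SiCH2Li/CeCl3 should add to the ketone at −78 °C to give the β-hydroxysilane F10, and acid (HF, MeCN) should induce elimination to 22.

## Further compounds

F1 | step 6 | methyl 7,7-dichloro-2,6-dimethyl-8-oxobicyclo[4.2.0]octane-2-carboxylate, cis-fused (C=O on labdane C5, CCl2 on C10) | O=C1[C@H]2[C@](C)(CCC[C@]2(C)C(=O)OC)C1(Cl)Cl
F2 | step 6 | methyl 1,1-dichloro-4,7a-dimethyl-2-oxooctahydro-1H-indene-4-carboxylate, cis-fused | O=C1C[C@H]2[C@](C)(CCC[C@]2(C)C(=O)OC)C1(Cl)Cl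
F3 | step 6 | trimethylsilyl enol ether of F2 (labdane C8=C6) | C[Si](C)(C)OC1=C[C@H]2[C@](C)(CCC[C@]2(C)C(=O)OC)C1(Cl)Cl
F4 | step 6 | siloxycyclopropane from F3 (CH2 added across C6=C8) | C[Si](C)(C)OC12CC1[C@H]3[C@](C)(CCC[C@]3(C)C(=O)OC)C2(Cl)Cl
F5 | step 6 | methyl 5,5,8-trichloro-1,4a-dimethyl-6-oxodecahydronaphthalene-1-carboxylate, cis-fused | O=C1CC(Cl)[C@H]2[C@](C)(CCC[C@]2(C)C(=O)OC)C1(Cl)Cl
F6 | step 6 | methyl 5,5-dichloro-1,4a-dimethyl-6-oxo-1,2,3,4,4a,5,6,8a-octahydronaphthalene-1-carboxylate, cis-fused | O=C1C=C[C@H]2[C@](C)(CCC[C@]2(C)C(=O)OC)C1(Cl)Cl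
F7 | step 10 | (3R)-5-acetoxy-3-methylpentanal | O=CC[C@H](C)CCOC(C)=O
F8 | step 10 | C9 aldol adduct of 14 with F7 (both C11 carbinol epimers) | O=C1C=C[C@H]2[C@](C)(CCC[C@]2(C)C(=O)OC)[C@H]1C(O)C[C@H](C)CCOC(C)=O
F9 | step 10 | O-phenyl thionocarbonate of F8 | O=C1C=C[C@H]2[C@](C)(CCC[C@]2(C)C(=O)OC)[C@H]1C(OC(=S)Oc3ccccc3)C[C@H](C)CCOC(C)=O
F10 | step 12 | 8-hydroxy-8-[(trimethylsilyl)methyl] adduct of 21 (β-hydroxysilane) | C[Si](C)(C)CC1(O)CC[C@H]2[C@](C)(CCC[C@]2(C)C(=O)OC)[C@H]1CC[C@H](C)CCOC(C)=O
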